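The bond on which the route rests is C7–C8 of the C18 acyl chain (numbered from the ester carbonyl). C8 is the allylic methylene beside the C9=C10 (Z)-olefin, so it can serve as an allylic electrophile, while C2–C7 is a plain methylene chain. The key step is a cobalt-catalysed SN2 alkyl–allyl coupling: the alkylzinc iodide made from the 7-iodoheptanoate of the fully assembled (3S)-vinyl diynyl carbinol carrying the trans-(2R,3R)-oxirane ring is joined to (2Z,5Z)-1-chloroundeca-2,5-diene. One operation should complete the skipped (9Z,12Z)-diene chain on the intact ene-diyne-epoxide ester, both Z-geometries arriving with the chloride.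

Key step: step 14

Remark: as drawn, the oxirane is trans (both ring carbons R) and the carbinol carbon is S; the route is planned for exactly this stereoisomer.

Step 1
Reactants: 1 (E)-dec-2-en-1-ol
Product: 2 [(2R,3R)-3-heptyloxiran-2-yl]methanol
Conditions: Ti(OiPr)4 (cat.), D-(−)-diethyl tartrate (cat.), TBHP, 4 Å MS, CH2Cl2, −20 °C
Reagents that add atoms: tert-butyl hydroperoxide CC(C)(C)OO
Why: Sharpless asymmetric epoxidation of a primary (E)-allylic alcohol, in which the titanium/D-(−)-tartrate complex should deliver oxygen to the face that gives the (2R,3R)-epoxy alcohol, the E-olefin fixing the trans relationship.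

Step 2
Reactants: 2 [(2R,3R)-3-heptyloxiran-2-yl]methanol
Product: 3 [(2R,3R)-3-heptyloxiran-2-yl]methyl trifluoromethanesulfonate (used crude at once)
Conditions: Tf2O, Et3N, CH2Cl2, −78 °C
Reagents that add atoms: triflic anhydride O=S(=O)(OS(=O)(=O)C(F)(F)F)C(F)(F)F
Why: O-sulfonylation of the primary alcohol at low temperature should give the epoxy triflate without touching the oxirane or its two stereocentres.

Step 3
Reactants: 3 [(2R,3R)-3-heptyloxiran-2-yl]methyl trifluoromethanesulfonate
Product: 4 trimethyl{3-[(2R,3R)-3-heptyloxiran-2-yl]prop-1-yn-1-yl}silane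
Conditions: TMSC≡CH, n-BuLi, THF/DMPU, −78 °C
Reagents that add atoms: (trimethylsilyl)acetylene C#C[Si](C)(C)C
Why: SN2 alkynylation of an epoxy triflate, where displacement of the primary triflate by the lithium acetylide at −78 °C should be much faster than attack on the oxirane, so both stereocentres are carried through unchanged.

Step 4
Reactants: 4 trimethyl{3-[(2R,3R)-3-heptyloxiran-2-yl]prop-1-yn-1-yl}silane
Product: 5 (2R,3R)-2-(3-bromoprop-2-yn-1-yl)-3-heptyloxirane
Conditions: NBS, AgNO3 (cat.), acetone, rt
Reagents that add atoms: N-bromosuccinimide O=C1CCC(=O)N1Br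
Why: silver-catalysed desilylative bromination, in which Ag(I) turns the alkynylsilane into a silver acetylide that NBS brominates under neutral conditions that should spare the oxirane.

Step 5
Reactants: 6 acrolein
Product: 7 rac-5-(trimethylsilyl)pent-1-en-4-yn-3-ol
Conditions: TMSC≡CH, n-BuLi, THF, −78 °C; then H2O
Reagents that add atoms: (trimethylsilyl)acetylene C#C[Si](C)(C)C
Why: 1,2-addition of a hard lithium acetylide to the enal carbonyl at −78 °C should give the racemic vinyl alkynyl carbinol.

Step 6
Reactants: 7 rac-5-(trimethylsilyl)pent-1-en-4-yn-3-ol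
Product: 8 (S)-5-(trimethylsilyl)pent-1-en-4-yn-3-ol (the unreacted enantiomer)
Conditions: lipase AK (Pseudomonas fluorescens), vinyl acetate, hexane, rt, run to just past half conversion
Reagents that add atoms: none
Why: lipase-catalysed kinetic resolution by irreversible transesterification, in which (Kazlauskas rule, silylethynyl as the large group) the (R)-alcohol should be acetylated and the (S)-alcohol recovered, its enantiopurity rising as conversion passes one half.

Step 7
Reactants: 8 (S)-5-(trimethylsilyl)pent-1-en-4-yn-3-ol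
Product: 9 (S)-pent-1-en-4-yn-3-ol (volatile; handled as a solution)
Conditions: K2CO3 (cat.), MeOH, 0 °C
Reagents that add atoms: none
Why: methanolysis of the C(sp)–Si bond by catalytic methoxide, which does not involve the carbinol centre.

Step 8
Reactants: 9 (S)-pent-1-en-4-yn-3-ol; 5 (2R,3R)-2-(3-bromoprop-2-yn-1-yl)-3-heptyloxirane
Product: 10 (3S)-8-[(2R,3R)-3-heptyloxiran-2-yl]oct-1-en-4,6-diyn-3-ol
Conditions: CuCl (cat.), NH2OH·HCl, n-BuNH2, H2O/Et2O, 0 °C, slow addition of 5
Reagents that add atoms: none
Why: Cadiot–Chodkiewicz coupling of the copper(I) acetylide of 9 with the 1-bromoalkyne should give the unsymmetrical 1,3-diyne, hydroxylamine keeping copper in the +1 state to suppress homocoupling, and no stereocentre is touched.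

Step 9
Reactants: 11 7-bromoheptanoic acid
Product: 12 7-iodoheptanoic acid
Conditions: NaI, acetone, reflux
Reagents that add atoms: sodium iodide [Na+].[I-]
Why: Finkelstein halide exchange, driven by precipitation of sodium bromide from acetone.

Step 10
Reactants: 10 (3S)-8-[(2R,3R)-3-heptyloxiran-2-yl]oct-1-en-4,6-diyn-3-ol; 12 7-iodoheptanoic acid
Product: 13 (3S)-8-[(2R,3R)-3-heptyloxiran-2-yl]oct-1-en-4,6-diyn-3-yl 7-iodoheptanoate
Conditions: DCC, DMAP (cat.), CH2Cl2, 0 °C → rt
Reagents that add atoms: none
Why: Steglich esterification through the acylpyridinium, which does not break the carbinol C–O bond, so 3S should be retained, and the neutral conditions should spare oxirane, diyne and primary iodide.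

Step 11
Reactants: 14 prop-2-yn-1-ol; 15 1-bromooct-2-yne
Product: 16 undeca-2,5-diyn-1-ol
Conditions: CuI, NaI, K2CO3, DMF, rt
Reagents that add atoms: none
Why: copper-mediated coupling of a terminal alkyne with a propargylic bromide should give the skipped diyne by direct substitution without allene formation.

Step 12
Reactants: 16 undeca-2,5-diyn-1-ol
Product: 17 (2Z,5Z)-undeca-2,5-dien-1-ol
Conditions: H2 (1 atm), P-2 Ni (Ni(OAc)2·4H2O/NaBH4), ethylenediamine, EtOH, rt
Reagents that add atoms: none
Why: syn-semihydrogenation of both alkynes on amine-poisoned P-2 nickel should set the two Z-olefins and stop at the diene.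

Step 13
Reactants: 17 (2Z,5Z)-undeca-2,5-dien-1-ol
Product: 18 (2Z,5Z)-1-chloroundeca-2,5-diene
Conditions: NCS, Me2S, CH2Cl2, −20 → 0 °C
Reagents that add atoms: N-chlorosuccinimide O=C1CCC(=O)N1Cl
Why: Corey–Kim chlorination, in which chloride displaces the alkoxysulfonium at the primary carbon by SN2, so neither allylic transposition nor Z/E isomerisation is expected.

Step 14
Reactants: 13 (3S)-8-[(2R,3R)-3-heptyloxiran-2-yl]oct-1-en-4,6-diyn-3-yl 7-iodoheptanoate; 18 (2Z,5Z)-1-chloroundeca-2,5-diene
Product: 20 (3S)-8-[(2R,3R)-3-heptyloxiran-2-yl]oct-1-en-4,6-diyn-3-yl (9Z,12Z)-octadeca-9,12-dienoate (target), via alkylzinc iodide 19 (not isolated)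
Conditions: Zn dust (activated), LiCl, THF, 25 °C; decant from zinc; then 18, CoBr2 (10 mol%), THF/NMP, −10 °C
Reagents that add atoms: none
Why: Zinc inserts into the primary C–I bond (LiCl-assisted) to give an alkylzinc iodide too weakly nucleophilic to attack the ester, the oxirane or the diyne; transmetalation to cobalt gives an alkylcobalt species that displaces chloride at the α-carbon (C8) of the primary allylic chloride and forms the C7–C8 bond by reductive elimination. The closest known reaction type is the cobalt-catalysed allylation of organozinc reagents with allylic chlorides, which is SN2-selective and retains the geometry of Z-allylic chlorides. No ring is closed and no stereocentre is formed; the three existing centres are remote from the reacting carbons and should stay untouched. The step needs α- over γ-regioselectivity, retention of the 2Z geometry, and chemoselectivity for the allylic chloride over the secondary allylic-propargylic ester, the oxirane and the diyne. These should be secured by the absence of copper (which would favour SN2' attack and could displace the propargylic ester) and of palladium(0) (which would ionise that ester), by the low temperature, and by the far higher reactivity of a primary allylic chloride than of a carboxylate leaving group towards the alkylcobalt intermediate.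

Compound list
1 | (E)-dec-2-en-1-ol | CCCCCCC/C=C/CO | starting material
2 | [(2R,3R)-3-heptyloxiran-2-yl]methanol | OC[C@H]1O[C@@H]1CCCCCCC | intermediate
3 | [(2R,3R)-3-heptyloxiran-2-yl]methyl trifluoromethanesulfonate | FC(F)(F)S(=O)(=O)OC[C@H]1O[C@@H]1CCCCCCC | intermediate
4 | trimethyl{3-[(2R,3R)-3-heptyloxiran-2-yl]prop-1-yn-1-yl}silane | C[Si](C)(C)C#CC[C@H]1O[C@@H]1CCCCCCC | intermediate
5 | (2R,3R)-2-(3-bromoprop-2-yn-1-yl)-3-heptyloxirane | BrC#CC[C@H]1O[C@@H]1CCCCCCC | intermediate
6 | acrolein (prop-2-enal) | C=CC=O | starting material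
7 | rac-5-(trimethylsilyl)pent-1-en-4-yn-3-ol | C=CC(O)C#C[Si](C)(C)C | intermediate
8 | (S)-5-(trimethylsilyl)pent-1-en-4-yn-3-ol | C=C[C@@H](C#C[Si](C)(C)C)O | intermediate
9 | (S)-pent-1-en-4-yn-3-ol | C=C[C@@H](C#C)O | intermediate
10 | (3S)-8-[(2R,3R)-3-heptyloxiran-2-yl]oct-1-en-4,6-diyn-3-ol | C=C[C@@H](C#CC#CC[C@H]1O[C@@H]1CCCCCCC)O | intermediate
11 | 7-bromoheptanoic acid | OC(=O)CCCCCCBr | starting material
12 | 7-iodoheptanoic acid | OC(=O)CCCCCCI | intermediate
13 | (3S)-8-[(2R,3R)-3-heptyloxiran-2-yl]oct-1-en-4,6-diyn-3-yl 7-iodoheptanoate | C=C[C@@H](C#CC#CC[C@H]1O[C@@H]1CCCCCCC)OC(=O)CCCCCCI | intermediate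
14 | prop-2-yn-1-ol | C#CCO | starting material
15 | 1-bromooct-2-yne | CCCCCC#CCBr | starting material
16 | undeca-2,5-diyn-1-ol | CCCCCC#CCC#CCO | intermediate
17 | (2Z,5Z)-undeca-2,5-dien-1-ol | CCCCC/C=C\C/C=C\CO | intermediate
18 | (2Z,5Z)-1-chloroundeca-2,5-diene | CCCCC/C=C\C/C=C\CCl | intermediate
19 | {7-[(3S)-8-[(2R,3R)-3-heptyloxiran-2-yl]oct-1-en-4,6-diyn-3-yl]oxy-7-oxoheptyl}zinc iodide | C=C[C@@H](C#CC#CC[C@H]1O[C@@H]1CCCCCCC)OC(=O)CCCCCC[Zn]I | intermediate
20 | (3S)-8-[(2R,3R)-3-heptyloxiran-2-yl]oct-1-en-4,6-diyn-3-yl (9Z,12Z)-octadeca-9,12-dienoate | C=C[C@@H](C#CC#CC[C@H]1O[C@@H]1CCCCCCC)OC(=O)CCCCCCC/C=C\C/C=C\CCCCC | target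

Total step count: 14. Longest linear sequence: 7 steps (steps 1, 2, 3, 4, 8, 10, 14).

Steps most likely to fail

Step 14. The zinc halide formed during insertion may open the oxirane, low-valent cobalt may oligomerise the diyne or ionise the allylic-propargylic ester, and the coupling may leak to γ-attack or Z→E isomerisation of the 2-olefin. The fallback moves the same C7–C8 union onto a substrate without sensitive groups and attaches the epoxy-diynol last. It sets out from 12: Fischer esterification (MeOH, cat. H2SO4) should give methyl 7-iodoheptanoate F1. Zinc insertion (Zn, LiCl, THF) should give (7-methoxy-7-oxoheptyl)zinc iodide F2. Cobalt-catalysed coupling of F2 with 18 should give methyl (9Z,12Z)-octadeca-9,12-dienoate F3, which can be purified on silver nitrate-impregnated silica if needed. Saponification (LiOH, THF/H2O) should give (9Z,12Z)-octadeca-9,12-dienoic acid F4, and DCC/DMAP esterification of F4 with 10 comes back to the route at 20.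

Step 8. The bromoalkyne or the alkyne may homocouple, the amine may open the oxirane, and the volatile 9 may be lost. The fallback forms the C3–C4 bond by carbonyl addition instead of sp–sp coupling. It sets out from 3: displacement with lithium (trimethylsilyl)butadiynide (from 1,4-bis(trimethylsilyl)buta-1,3-diyne and MeLi·LiBr, THF/DMPU, −78 °C) should give trimethyl{5-[(2R,3R)-3-heptyloxiran-2-yl]penta-1,3-diyn-1-yl}silane F5. K2CO3/MeOH should give (2R,3R)-2-heptyl-3-(penta-2,4-diyn-1-yl)oxirane F6. Deprotonation (n-BuLi, THF, −78 °C) and addition to acrolein 6 should give (3RS)-8-[(2R,3R)-3-heptyloxiran-2-yl]oct-1-en-4,6-diyn-3-ol F7 as a pair of C3 epimers. Lipase AK with vinyl acetate should acetylate the 3R epimer to (3R)-8-[(2R,3R)-3-heptyloxiran-2-yl]oct-1-en-4,6-diyn-3-yl acetate F8 and leave the 3S epimer, which is separated by chromatography and comes back to the route at 10.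

Step 3. The acetylide may attack the oxirane instead of the primary carbon, or the triflate may decompose before it is displaced. The fallback installs the alkyne before the oxirane and sets both oxirane centres by catalyst control on the olefin. It sets out from 1: PBr3 (Et2O, 0 °C) should give (E)-1-bromodec-2-ene F9. Copper-catalysed coupling with (trimethylsilyl)ethynylmagnesium bromide (CuBr·SMe2 cat., THF) should give (E)-trimethyl(dodec-4-en-1-yn-1-yl)silane F10. Shi epoxidation of F10 (D-fructose-derived ketone, Oxone, K2CO3, MeCN/dimethoxymethane/H2O, 0 °C) should give the (R,R)-trans-epoxide and comes back to the route at 4.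

Further compounds
F1 | step 14 | methyl 7-iodoheptanoate | COC(=O)CCCCCCI
F2 | step 14 | (7-methoxy-7-oxoheptyl)zinc iodide | COC(=O)CCCCCC[Zn]I
F3 | step 14 | methyl (9Z,12Z)-octadeca-9,12-dienoate | CCCCC/C=C\C/C=C\CCCCCCCC(=O)OC
F4 | step 14 | (9Z,12Z)-octadeca-9,12-dienoic acid | CCCCC/C=C\C/C=C\CCCCCCCC(O)=O
F5 | step 8 | trimethyl{5-[(2R,3R)-3-heptyloxiran-2-yl]penta-1,3-diyn-1-yl}silane | C[Si](C)(C)C#CC#CC[C@H]1O[C@@H]1CCCCCCC
F6 | step 8 | (2R,3R)-2-heptyl-3-(penta-2,4-diyn-1-yl)oxirane | C#CC#CC[C@H]1O[C@@H]1CCCCCCC
F7 | step 8 | (3RS)-8-[(2R,3R)-3-heptyloxiran-2-yl]oct-1-en-4,6-diyn-3-ol | C=CC(O)C#CC#CC[C@H]1O[C@@H]1CCCCCCC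
F8 | step 8 | (3R)-8-[(2R,3R)-3-heptyloxiran-2-yl]oct-1-en-4,6-diyn-3-yl acetate | C=C[C@H](C#CC#CC[C@H]1O[C@@H]1CCCCCCC)OC(C)=O
F9 | step 3 | (E)-1-bromodec-2-ene | CCCCCCC/C=C/CBr
F10 | step 3 | (E)-trimethyl(dodec-4-en-1-yn-1-yl)silane | CCCCCCC/C=C/CC#C[Si](C)(C)C
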